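## Retrosynthetic overview

1. Ring A carries the ester carbon at C1, oxygen at C2 and C4, and CH3 at C6. This is the alternating pattern of a folded eight-carbon 3,5,7-triketo acid. Its ester oxygen sits on the benzylic CH2 of ring B, and the C3 formyl group lies between the two hydroxyls.
2. 19 ⇒ 18 (remove two MOM groups and the t-Bu group) ⇒ 16 (remove the C3 formyl group). Only ring A has free phenols to direct a magnesium-mediated formylation.
3. 16 ⇒ 14: the ring A C1–C6 bond (chain C2···C7) is opened to an acyclic triketo ester that already holds the ring B benzyl ester.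
4. 14 ⇒ ring B alcohol 7 plus acylketene 13, released from diketo-dioxinone 12, which comes from two acylations of dioxinone 8.
5. 7 ⇒ symmetric 3,5-dihydroxy-4-methylbenzoic acid 1 (reduction, then ortho-lithiation/Boc2O). Ring B is bought, and ring A is the only ring formed (step 9).

Key step: step 9

Remark: the target has no stereocentre and no stereogenic axis. It is achiral, so the given SMILES describes a single compound and no step has to control configuration.

## Route

Step 1
Reactants: 1 3,5-dihydroxy-4-methylbenzoic acid
Product: 2 methoxymethyl 3,5-bis(methoxymethoxy)-4-methylbenzoate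
Conditions: MOMCl (3.5 equiv), i-Pr2NEt, CH2Cl2, 0 °C → rt
Reagents that add atoms: chloromethyl methyl ether, COCCl
Why: O-alkylation by the oxocarbenium-type electrophile caps both phenols and the carboxyl group in one operation, and the MOM ester is as good a substrate for hydride reduction as a methyl ester.

Step 2
Reactants: 2 methoxymethyl 3,5-bis(methoxymethoxy)-4-methylbenzoate
Product: 3 [3,5-bis(methoxymethoxy)-4-methylphenyl]methanol
Conditions: LiAlH4, THF, 0 °C; Fieser work-up
Reagents that add atoms: none
Why: This is a standard LiAlH4 ester reduction, and the aryl MOM acetals are inert to hydride and base.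

Step 3
Reactants: 3 [3,5-bis(methoxymethoxy)-4-methylphenyl]methanol
Product: 4 5-{[(2-methoxypropan-2-yl)oxy]methyl}-1,3-bis(methoxymethoxy)-2-methylbenzene
Conditions: 2-methoxypropene, PPTS (cat.), CH2Cl2, 0 °C; Et3N quench
Reagents that add atoms: 2-methoxypropene, COC(C)=C
Why: Acid-catalysed addition of the alcohol to the enol ether gives an achiral mixed ketal that withstands butyllithium, cannot migrate from oxygen to the lithiated carbon as a silyl group could (retro-Brook), and later leaves under much milder acid than a MOM ether.

Step 4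
Reactants: 4 5-{[(2-methoxypropan-2-yl)oxy]methyl}-1,3-bis(methoxymethoxy)-2-methylbenzene
Product: 6 tert-butyl 6-{[(2-methoxypropan-2-yl)oxy]methyl}-2,4-bis(methoxymethoxy)-3-methylbenzoate, via aryllithium 5 (not isolated)
Conditions: n-BuLi, THF, 0 °C; then Boc2O, −78 °C → rt
Reagents that add atoms: di-tert-butyl dicarbonate, CC(C)(C)OC(=O)OC(=O)OC(C)(C)C
Why: In this directed ortho-metalation the two ring hydrogens are equivalent by symmetry and each lies between an OMOM group and the CH2O-ketal arm, so cooperative coordination should give one aryllithium, whose acylation by Boc2O installs the tert-butyl ester directly and stops there because the di-ortho-substituted ester resists a second addition.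

Step 5
Reactants: 6 tert-butyl 6-{[(2-methoxypropan-2-yl)oxy]methyl}-2,4-bis(methoxymethoxy)-3-methylbenzoate
Product: 7 tert-butyl 6-(hydroxymethyl)-2,4-bis(methoxymethoxy)-3-methylbenzoate
Conditions: AcOH/THF/H2O, rt
Reagents that add atoms: none
Why: Selective ketal hydrolysis works because the tertiary oxocarbenium ion of the methoxypropyl group forms far faster than the primary one of an aryl MOM ether, dilute AcOH leaves the tert-butyl ester alone, and the oxygen is released as a neutral hydroxyl and never as an alkoxide, so closure onto the neighbouring ester (phthalide) should stay slow.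

Step 6
Reactants: 8 2,2,6-trimethyl-4H-1,3-dioxin-4-one
Product: 10 2,2-dimethyl-6-(2-oxopropyl)-4H-1,3-dioxin-4-one, via lithium dienolate 9 (not isolated)
Conditions: 8 (2 equiv), LiHMDS (2 equiv), THF, −78 °C; AcCl (1 equiv), −78 → −20 °C; aq NH4Cl
Reagents that add atoms: acetyl chloride, CC(=O)Cl
Why: This is a Claisen-type γ-C-acylation of the vinylogous lithium enolate of the dioxinone, and the second equivalent of dienolate takes up the more acidic proton of the product.

Step 7
Reactants: 10 2,2-dimethyl-6-(2-oxopropyl)-4H-1,3-dioxin-4-one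
Product: 12 6-(2,4-dioxopentyl)-2,2-dimethyl-4H-1,3-dioxin-4-one, via dilithio dianion 11 (not isolated)
Conditions: LDA (2.2 equiv), THF, −78 → −40 °C; MeC(O)N(OMe)Me, −78 → −10 °C; cold 1 M HCl quench
Reagents that add atoms: N-methoxy-N-methylacetamide, CC(=O)N(C)OC
Why: In this dianion acylation the last-formed, least stabilised terminal enolate carbon is the nucleophilic site, and the Weinreb amide holds the adduct as a chelated tetrahedral intermediate until the cold acid quench, which prevents over-acylation and premature cyclisation.

Step 8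
Reactants: 7 tert-butyl 6-(hydroxymethyl)-2,4-bis(methoxymethoxy)-3-methylbenzoate; 12 6-(2,4-dioxopentyl)-2,2-dimethyl-4H-1,3-dioxin-4-one
Product: 14 [2-(tert-butoxycarbonyl)-3,5-bis(methoxymethoxy)-4-methylphenyl]methyl 3,5,7-trioxooctanoate, via acylketene 13 (not isolated)
Conditions: 12 (1.2 equiv), PhMe, 110 °C, about 1 h; concentrate and use crude
Reagents that add atoms: none
Why: Thermal retro-hetero-Diels–Alder cleavage of the dioxinone expels acetone, and the primary benzylic alcohol adds to the acylketene under neutral conditions, so the inter-ring ester is made without activating a hindered 2,6-disubstituted benzoic acid and without any base that would drive 7 to the phthalide.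

Step 9
Reactants: 14 [2-(tert-butoxycarbonyl)-3,5-bis(methoxymethoxy)-4-methylphenyl]methyl 3,5,7-trioxooctanoate
Product: 16 [2-(tert-butoxycarbonyl)-3,5-bis(methoxymethoxy)-4-methylphenyl]methyl 2,4-dihydroxy-6-methylbenzoate, via cyclic aldol 15 (not isolated)
Conditions: K2CO3, i-PrOH/CH2Cl2, rt; then AcOH, rt
Reagents that add atoms: none
Why: Carbonate equilibrates the enolates of 14, and the C2 carbon (between ester C1 and ketone C3) adds to the terminal methyl ketone C7, forming the C2–C7 bond (ring A C1–C6) in aldol 15; E1cB loss of water and enolisation of the C3 and C5 carbonyl groups, completed on acidification with AcOH, give the resorcinol with the ester at C1, OH at C2 and C4, and CH3 at C6. The closest known reaction type is the biomimetic aldol cycloaromatisation of 3,5,7-triketo esters obtained by acylketene trapping, which is established for orsellinate and other resorcylate esters. The one ring closes as a carbocycle in the favoured 6-(enolendo)-exo-trig mode. The two stereocentres of 15 form without control and vanish on aromatisation, so nothing stereochemical has to be secured. The selectivity needed is aldol closure (C2 to C7) over Claisen closure (C6 to C1) and over pyrone formation (C5 enol oxygen to C1), both of which would expel the ring B alkoxide. It is secured because the unhindered methyl ketone is a much better electrophile than the ester carbonyl, which is also shielded by the bulky benzyl group, because the weak carbonate base brings no alkoxide or chelating divalent metal that would favour acyl transfer, and because the reversible aldol is drained irreversibly by aromatisation.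

Step 10
Reactants: 16 [2-(tert-butoxycarbonyl)-3,5-bis(methoxymethoxy)-4-methylphenyl]methyl 2,4-dihydroxy-6-methylbenzoate
Product: 18 [2-(tert-butoxycarbonyl)-3,5-bis(methoxymethoxy)-4-methylphenyl]methyl 3-formyl-2,4-dihydroxy-6-methylbenzoate, via hydroxymethyl intermediate 17 (not isolated)
Conditions: anhydrous MgCl2, Et3N, (CH2O)n, MeCN, reflux; brief work-up with cold dilute HCl
Reagents that add atoms: paraformaldehyde (as formaldehyde), C=O
Why: In this Casnati–Skattebøl ortho-formylation, magnesium-phenoxide-bound formaldehyde is delivered to an ortho carbon and the alkoxide of 17 is oxidised by a second formaldehyde (Oppenauer-type hydride shift); ring B has no free phenol and stays untouched, C3 is ortho to both magnesium phenoxides (the C2 one has no other free ortho site) and less crowded than C5 next to the methyl group, and the basic medium spares the MOM ethers and the tert-butyl ester.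

Step 11
Reactants: 18 [2-(tert-butoxycarbonyl)-3,5-bis(methoxymethoxy)-4-methylphenyl]methyl 3-formyl-2,4-dihydroxy-6-methylbenzoate
Product: 19 alectorialic acid, 6-{[(3-formyl-2,4-dihydroxy-6-methylbenzoyl)oxy]methyl}-2,4-dihydroxy-3-methylbenzoic acid
Conditions: TFA/CH2Cl2 with a little H2O, 0 °C → rt
Reagents that add atoms: none
Why: Acidolysis cleaves the tert-butyl ester (alkyl–oxygen fission to isobutene) and hydrolyses both aryl MOM acetals, while the inter-ring benzylic ester should hold because both ring B oxygens are meta to the CH2 and the ortho carboxyl group is electron-withdrawing, so no stabilised benzylic cation can form.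

## Compound list

1 | 3,5-dihydroxy-4-methylbenzoic acid | Cc1c(O)cc(C(=O)O)cc1O | starting material
2 | methoxymethyl 3,5-bis(methoxymethoxy)-4-methylbenzoate | COCOC(=O)c1cc(OCOC)c(C)c(OCOC)c1 | intermediate
3 | [3,5-bis(methoxymethoxy)-4-methylphenyl]methanol | OCc1cc(OCOC)c(C)c(OCOC)c1 | intermediate
4 | 5-{[(2-methoxypropan-2-yl)oxy]methyl}-1,3-bis(methoxymethoxy)-2-methylbenzene | COC(C)(C)OCc1cc(OCOC)c(C)c(OCOC)c1 | intermediate
5 | 2-{[(2-methoxypropan-2-yl)oxy]methyl}-4,6-bis(methoxymethoxy)-5-methylphenyllithium | [Li]c1c(COC(C)(C)OC)cc(OCOC)c(C)c1OCOC | intermediate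
6 | tert-butyl 6-{[(2-methoxypropan-2-yl)oxy]methyl}-2,4-bis(methoxymethoxy)-3-methylbenzoate | COC(C)(C)OCc1cc(OCOC)c(C)c(OCOC)c1C(=O)OC(C)(C)C | intermediate
7 | tert-butyl 6-(hydroxymethyl)-2,4-bis(methoxymethoxy)-3-methylbenzoate | OCc1cc(OCOC)c(C)c(OCOC)c1C(=O)OC(C)(C)C | intermediate
8 | 2,2,6-trimethyl-4H-1,3-dioxin-4-one | CC1=CC(=O)OC(C)(C)O1 | starting material
9 | lithium 2,2-dimethyl-6-methylidene-1,3-dioxin-4-olate | C=C1C=C(O[Li])OC(C)(C)O1 | intermediate
10 | 2,2-dimethyl-6-(2-oxopropyl)-4H-1,3-dioxin-4-one | CC(=O)CC1=CC(=O)OC(C)(C)O1 | intermediate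
11 | dilithio dianion of 10 (ring enolate plus terminal enolate) | C=C(O[Li])C=C1C=C(O[Li])OC(C)(C)O1 | intermediate
12 | 6-(2,4-dioxopentyl)-2,2-dimethyl-4H-1,3-dioxin-4-one | CC(=O)CC(=O)CC1=CC(=O)OC(C)(C)O1 | intermediate
13 | 3,5,7-trioxooct-1-en-1-one (acylketene) | CC(=O)CC(=O)CC(=O)C=C=O | intermediate
14 | [2-(tert-butoxycarbonyl)-3,5-bis(methoxymethoxy)-4-methylphenyl]methyl 3,5,7-trioxooctanoate | CC(=O)CC(=O)CC(=O)CC(=O)OCc1cc(OCOC)c(C)c(OCOC)c1C(=O)OC(C)(C)C | intermediate
15 | [2-(tert-butoxycarbonyl)-3,5-bis(methoxymethoxy)-4-methylphenyl]methyl 2-hydroxy-2-methyl-4,6-dioxocyclohexane-1-carboxylate (transient stereoisomer mixture) | CC1(O)CC(=O)CC(=O)C1C(=O)OCc1cc(OCOC)c(C)c(OCOC)c1C(=O)OC(C)(C)C | intermediate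
16 | [2-(tert-butoxycarbonyl)-3,5-bis(methoxymethoxy)-4-methylphenyl]methyl 2,4-dihydroxy-6-methylbenzoate | Cc1cc(O)cc(O)c1C(=O)OCc1cc(OCOC)c(C)c(OCOC)c1C(=O)OC(C)(C)C | intermediate
17 | [2-(tert-butoxycarbonyl)-3,5-bis(methoxymethoxy)-4-methylphenyl]methyl 2,4-dihydroxy-3-(hydroxymethyl)-6-methylbenzoate (present as its magnesium salt) | Cc1cc(O)c(CO)c(O)c1C(=O)OCc1cc(OCOC)c(C)c(OCOC)c1C(=O)OC(C)(C)C | intermediate
18 | [2-(tert-butoxycarbonyl)-3,5-bis(methoxymethoxy)-4-methylphenyl]methyl 3-formyl-2,4-dihydroxy-6-methylbenzoate | Cc1cc(O)c(C=O)c(O)c1C(=O)OCc1cc(OCOC)c(C)c(OCOC)c1C(=O)OC(C)(C)C | intermediate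
19 | alectorialic acid | Cc1cc(O)c(C=O)c(O)c1C(=O)OCc1cc(O)c(C)c(O)c1C(=O)O | target

## Step count and risks

Total step count: 11. Longest linear sequence: 9 (steps 1–5, then 8–11).

**Step 9.**
- Risk: the triketo ester may cyclise by acyl transfer (Claisen closure or pyrone formation). This would lose the ring B alkoxide, which then closes to the phthalide. Dehydration of the aldol may also stall.
- Fallback: it sets out from 12 and 7 and comes back at 16. The same carbon–carbon bond is closed on the dioxinone itself, where no alkoxide can be expelled.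
- Et3N in CH2Cl2 at rt should convert 12 into 7-hydroxy-2,2,5-trimethyl-4H-1,3-benzodioxin-4-one F1. Aqueous KOH in DMSO followed by cold acidification opens it to 2,4-dihydroxy-6-methylbenzoic acid F2.
- In parallel, an Appel reaction on 7 (CBr4, PPh3, CH2Cl2, 0 °C) gives tert-butyl 6-(bromomethyl)-2,4-bis(methoxymethoxy)-3-methylbenzoate F3, which is used at once.
- The carboxylate of F2 (KHCO3, DMF, rt) is then alkylated by F3 at oxygen. This SN2 reaction at the benzylic carbon is indifferent to the crowding around the acyl carbon, and it delivers 16. The path also avoids heating alcohol 7.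

**Step 10.**
- Risk: site selectivity between C3 and C5 may be poor, a second formylation may occur, or the ester-deactivated magnesium phenoxide may react slowly.
- Fallback: it sets out from 16 and comes back at 19. The competing directing group is removed instead of relying on intrinsic site preference.
- MOMCl (1 equiv) with i-Pr2NEt in CH2Cl2 at 0 °C should cap only the C4 hydroxyl, because the C2 hydroxyl is tied up in the hydrogen bond to the ester. The product is [2-(tert-butoxycarbonyl)-3,5-bis(methoxymethoxy)-4-methylphenyl]methyl 2-hydroxy-4-(methoxymethoxy)-6-methylbenzoate F4.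
- The single remaining phenoxide has C3 as its only free ortho carbon, so magnesium-mediated delivery of formaldehyde cannot reach C5. It should give [2-(tert-butoxycarbonyl)-3,5-bis(methoxymethoxy)-4-methylphenyl]methyl 3-formyl-2-hydroxy-4-(methoxymethoxy)-6-methylbenzoate F5.
- The conditions of step 11 then remove three MOM groups and the tert-butyl group to give 19.

**Step 11.**
- Risk: protic acid may cause loss of CO2 from the freed ring B resorcylic acid. The freed carboxyl group may attack the benzylic carbon and expel the ring A acid (phthalide formation). Methoxymethyl cations may be captured by the aromatic rings.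
- Fallback: it sets out from 18 and comes back at 19 and avoids Brønsted acid.
- TMSOTf with 2,2′-bipyridyl in MeCN/CH2Cl2 at 0 °C exchanges the aryl MOM ethers for aryl silyl ethers. More TMSOTf with 2,6-lutidine converts the tert-butyl ester into the silyl ester, and the ring A phenols are silylated along the way.
- This gives [4-methyl-3,5-bis(trimethylsilyloxy)-2-(trimethylsilyloxycarbonyl)phenyl]methyl 3-formyl-6-methyl-2,4-bis(trimethylsilyloxy)benzoate F6. Stirring with pH 7 buffer hydrolyses all five Si–O bonds to give 19.

Further compounds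
F1 | step 9 | 7-hydroxy-2,2,5-trimethyl-4H-1,3-benzodioxin-4-one | Cc1cc(O)cc2c1C(=O)OC(C)(C)O2
F2 | step 9 | 2,4-dihydroxy-6-methylbenzoic acid | Cc1cc(O)cc(O)c1C(=O)O
F3 | step 9 | tert-butyl 6-(bromomethyl)-2,4-bis(methoxymethoxy)-3-methylbenzoate | BrCc1cc(OCOC)c(C)c(OCOC)c1C(=O)OC(C)(C)C
F4 | step 10 | [2-(tert-butoxycarbonyl)-3,5-bis(methoxymethoxy)-4-methylphenyl]methyl 2-hydroxy-4-(methoxymethoxy)-6-methylbenzoate | Cc1cc(OCOC)cc(O)c1C(=O)OCc1cc(OCOC)c(C)c(OCOC)c1C(=O)OC(C)(C)C
F5 | step 10 | [2-(tert-butoxycarbonyl)-3,5-bis(methoxymethoxy)-4-methylphenyl]methyl 3-formyl-2-hydroxy-4-(methoxymethoxy)-6-methylbenzoate | Cc1cc(OCOC)c(C=O)c(O)c1C(=O)OCc1cc(OCOC)c(C)c(OCOC)c1C(=O)OC(C)(C)C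
F6 | step 11 | [4-methyl-3,5-bis(trimethylsilyloxy)-2-(trimethylsilyloxycarbonyl)phenyl]methyl 3-formyl-6-methyl-2,4-bis(trimethylsilyloxy)benzoate | Cc1cc(O[Si](C)(C)C)c(C=O)c(O[Si](C)(C)C)c1C(=O)OCc1cc(O[Si](C)(C)C)c(C)c(O[Si](C)(C)C)c1C(=O)O[Si](C)(C)C
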